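This reaction is slow, and the question is what more catalyst buys. A single-handed free catalyst binds either substrate. Each bound form then takes up reagent, which dissolves from the gas, and two free catalyst can pair into a resting dimer, the proposed off-cycle resting state.

in all of them: left-handed substrate 0.40 M; right-handed substrate 0.40 M; gas 87 mM (held)

| charge | free catalyst | remark | time |
|---|---|---|---|
| autumn | 5 mol% | run made earlier |  |
| noon | 20 mol% | run made earlier |  |
| flask | 10 mol% |  | 40 min |

- autumn (time / min: left-handed product / %, right-handed product / %, left-handed substrate / %): 8.00: 2.3, 0.8, 47.6; 15.0: 3.0, 1.1, 45.4; 25.0: 6.8, 2.0, 41.2; 30.0: 7.8, 2.3, 39.3; 40.0: 10.1, 4.1, 36.4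
- noon (time / min: left-handed product / %, right-handed product / %, left-handed substrate / %): 3.00: 0.6, 0, 47.8; 6.00: 2.0, 0.3, 46.9; 12.0: 5.2, 0.8, 43.6; 20.0: 8.9, 2.6, 38.8; 40.0: 15.4, 8.3, 28.6

(readings scatter by 0.5 percentage points)

1. excess of left-handed product over right-handed product in the product at 4.0 min
2. excess of left-handed product over right-handed product in the product at 40 min
3. part of the left-handed substrate and right-handed substrate charged together that has reacted at 40 min

- free catalyst is single-handed; left-handed substrate and right-handed substrate are mirror images of each other, charged as a racemate, each of them at the stated concentration
- at the start none of reagent is dissolved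
- steps that have been proposed: gas <-> reagent; free catalyst + left-handed substrate <-> catalyst intermediate A; free catalyst + right-handed substrate <-> catalyst intermediate B; reagent + catalyst intermediate A -> free catalyst + left-handed product; left-handed product <-> right-handed product; 2 free catalyst <-> resting dimer; reagent + catalyst intermediate B -> free catalyst + right-handed product
- an excess is the difference of the two amounts in percent of their sum
- an excess is below zero if the other one leads

The autumn run looks nearly the same as the flask: the same substrates and gas, with 5 mol% of catalyst against 10 mol%. To carry it across we need a rule, which we read from the autumn and noon runs together. At 40.0 min the autumn run holds 14.2% of product, both hands counted, and the noon run 23.7%. So 4.00 times the catalyst gave 1.67 times the product, and the product grew less than the catalyst.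

The ratio of the two logarithms, 0.369, is a reading we call the loading exponent: the power of the loading that the product follows at a fixed time, with the substrates and gas charged as in these runs. Where the dimer outweighs every other form of the catalyst, free catalyst follows the power 0.5 of the loading, and our reading for the product lies lower than that. At that time the noon run also had less left-handed substrate left than the autumn run, 28.6% against 36.4%.

Our reckoning for the flask is 18.3% of product. Going round once more, the reacted part also counts substrate held on the catalyst. With one substrate per catalyst that adds at most 5.00% of the total charged, so we expect between 18.3% and 23.3%.

The forecast gives an excess of 70% at 4.0 min (range 55% to 85%), an excess of 36% at 40 min (29% to 44%) and 19% reacted (16% to 24%), and it calls the catalyst dependence “close to half order, as expected for a resting dimer”. Our exponent reads lower than that, but the forecast drew on the same two runs, so the nearness of its figure to ours is no check.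

The flask gives an excess of 73.3% at 4.0 min, an excess of 34.7% at 40 min and 20.8% reacted.

    gas ⇌ reagent, rate k1*(csat - [reagent]) (kL = 0.00170 /s)
    free catalyst + left-handed substrate ⇌ catalyst intermediate A (K = 5.20 /M, k = 1.20 /M/s)
    free catalyst + right-handed substrate ⇌ catalyst intermediate B (K = 3.40 /M, k = 1.70 /M/s)
    reagent + catalyst intermediate A → free catalyst + left-handed product (k = 0.210 /M/s)
    left-handed product ⇌ right-handed product (k = 3.90 × 10⁻⁴ /s)
    2 free catalyst ⇌ resting dimer, settled at all times (K = 590 /M)
    reagent + catalyst intermediate B → free catalyst + right-handed product (k = 0.0380 /M/s)

At 40.0 min the flask holds 19.3% as product, and its resting dimer holds 59.9% of the catalyst charged, more than the 28.9% in the two intermediates together. Now take the neighbouring flask with 2.5 mol% of free catalyst. From the autumn run, the loading exponent gives 11.0% of product there, and at 40.0 min that flask holds 10.7%.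

All runs are calculated with constants of no real substance, and the scatter is random.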